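**Retrosynthetic overview**

1. Feature: in ring A (C1 acyloxy CH, C2 CHOH, C3 methyl-bearing oxirane carbon, C4 oxirane CH, C5 CH2, C6 CH with the chain) the four contiguous oxygenated carbons C1–C4 beside the C5 methylene are C4–C1 of a 2-C-methyl-D-allo-hexopyranoside, whose O2, O3 and O4 are all cis.
2. Late disconnections: the C2 O–PMB bond, the side-chain oxirane (epoxidation of a prenyl alkene), the C1 and C8 esters, the prenyl group (cross-metathesis), C8–C9 (asymmetric allylation of a 2-substituted acrolein), C7=CH2 (α-methylenation), C6–C7 (olefination of a C6 ketone, then hydroxyl-directed hydrogenation).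
3. The ring-A oxirane is cut to a C3 tertiary alkoxide and a C4 α-mesylate (closure with inversion), so the carbocycle must carry a C4 hydroxyl trans to the C3 oxygen.
4. Ring A is cut at C4–C5: intramolecular aldol closure (Ferrier carbocyclization) of a 6-deoxyhex-5-enopyranoside. Sugar O3 and O4 carry different groups (PMB, TBS) because in the target C2–OH is free and C1–OH is acylated.
5. The hexenopyranoside comes in seven steps from methyl 2,3-anhydro-4,6-O-benzylidene-α-D-mannopyranoside. Ring order: ring A (step 8), ring-A oxirane (step 14), side-chain oxirane (step 22).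

Key step: step 8

Remark: β is the face of ring A that carries the C1, C2 and C3 oxygens and α the opposite face; the chain is C7 (C=CH2), C8 (CH–O-acyl), C9 (CH2), C10 (oxirane CH), C11 (CMe2); sugars keep carbohydrate numbering; 1, 24 and 31 are assumed to be bought as single enantiomers.

**Route**

Step 1
Reactants: 1 methyl 2,3-anhydro-4,6-O-benzylidene-α-D-mannopyranoside; 2 4-methoxybenzyl alcohol
Product: 3 methyl 4,6-O-benzylidene-3-O-(4-methoxybenzyl)-α-D-altropyranoside
Conditions: NaH (1.5 equiv), 2 (neat, 10 equiv), 110 °C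
Reagents that add atoms: 4-methoxybenzyl alcohol (2), COc1ccc(CO)cc1
Why: Alkoxide opening of the rigid anhydro sugar follows the Fürst–Plattner (trans-diaxial) rule, so the nucleophile should enter at C3 from the α face with SN2 inversion and leave a free axial 2-OH.

Step 2
Reactants: 3 methyl 4,6-O-benzylidene-3-O-(4-methoxybenzyl)-α-D-altropyranoside
Product: 4 methyl 4,6-O-benzylidene-3-O-(4-methoxybenzyl)-α-D-ribo-hexopyranosid-2-ulose
Conditions: Dess–Martin periodinane, CH2Cl2, rt
Reagents that add atoms: none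
Why: Dess–Martin oxidation turns the only free hydroxyl into the C2 ketone under non-basic conditions, so the axial C3 ether next to the new carbonyl should not epimerise.

Step 3
Reactants: 4 methyl 4,6-O-benzylidene-3-O-(4-methoxybenzyl)-α-D-ribo-hexopyranosid-2-ulose; 5 methylmagnesium bromide
Product: 6 methyl 4,6-O-benzylidene-3-O-(4-methoxybenzyl)-2-C-methyl-α-D-allopyranoside
Conditions: 5, THF, −78 to 0 °C; aq. NH4Cl
Reagents that add atoms: methylmagnesium bromide (5), C[Mg]Br
Why: Grignard 1,2-addition to the conformationally locked 2-ulose should occur from the β face, anti to the axial C1 methoxy and C3 PMB-oxy groups, which sets the tertiary carbinol with O2 cis to O3 and O4.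

Step 4
Reactants: 6 methyl 4,6-O-benzylidene-3-O-(4-methoxybenzyl)-2-C-methyl-α-D-allopyranoside
Product: 7 methyl 3-O-(4-methoxybenzyl)-2-C-methyl-α-D-allopyranoside
Conditions: AcOH/H2O 4:1, 60 °C
Reagents that add atoms: none
Why: Acid-catalysed acetal hydrolysis frees O4 and O6, while the PMB ether, the methyl glycoside and the tertiary alcohol tolerate warm aqueous acetic acid.

Step 5
Reactants: 7 methyl 3-O-(4-methoxybenzyl)-2-C-methyl-α-D-allopyranoside
Product: 8 methyl 6-deoxy-6-iodo-3-O-(4-methoxybenzyl)-2-C-methyl-α-D-allopyranoside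
Conditions: iodine, PPh3, imidazole, THF, 60 °C
Reagents that add atoms: iodine, [I][I]
Why: Garegg–Samuelsson iodination (Appel-type SN2 displacement of an alkoxyphosphonium ion) is selective for the primary hydroxyl over the secondary and tertiary ones.

Step 6
Reactants: 8 methyl 6-deoxy-6-iodo-3-O-(4-methoxybenzyl)-2-C-methyl-α-D-allopyranoside
Product: 9 methyl 4-O-(tert-butyldimethylsilyl)-6-deoxy-6-iodo-3-O-(4-methoxybenzyl)-2-C-methyl-α-D-allopyranoside
Conditions: TBSOTf (1.1 equiv), 2,6-lutidine, CH2Cl2, −78 to 0 °C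
Reagents that add atoms: tert-butyldimethylsilyl triflate, CC(C)(C)[Si](C)(C)OS(=O)(=O)C(F)(F)F
Why: Silylation should take place at the secondary 4-OH in preference to the hindered tertiary 2-OH and puts on the future C1 oxygen of ring A a group that survives the carbocyclization.

Step 7
Reactants: 9 methyl 4-O-(tert-butyldimethylsilyl)-6-deoxy-6-iodo-3-O-(4-methoxybenzyl)-2-C-methyl-α-D-allopyranoside
Product: 10 methyl 4-O-(tert-butyldimethylsilyl)-6-deoxy-3-O-(4-methoxybenzyl)-2-C-methyl-α-D-ribo-hex-5-enopyranoside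
Conditions: DBU, THF, reflux
Reagents that add atoms: none
Why: E2 dehydrohalogenation of the primary iodide gives the exocyclic enol ether, the standard entry to 6-deoxyhex-5-enopyranosides.

Step 8
Reactants: 10 methyl 4-O-(tert-butyldimethylsilyl)-6-deoxy-3-O-(4-methoxybenzyl)-2-C-methyl-α-D-ribo-hex-5-enopyranoside
Product: 12 (2S,3R,4S,5R)-2-(tert-butyldimethylsilyloxy)-4,5-dihydroxy-3-(4-methoxybenzyloxy)-4-methylcyclohexanone [ring A: C6 ketone; 1β-OTBS; 2β-OPMB; 3β-OH; 3α-CH3; 4α-OH], via open-chain mercurio keto-aldehyde 11 (not isolated)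
Conditions: Hg(OCOCF3)2 (0.1 equiv), acetone/H2O 2:1, rt
Reagents that add atoms: water, O
Why: Divalent mercury adds to the electron-rich exocyclic enol ether (hydroxymercuration at sugar C5/C6), the hemiketal collapses with loss of methanol to the 1,5-dicarbonyl mercurial 11, and its α-mercurio ketone adds as an enolate to the aldehyde, the mercury salt being released on protonation; this is the Ferrier carbocyclization of 6-deoxyhex-5-enopyranosides to 2-deoxyinososes. Ring A closes through the former sugar C6–C1 bond (C5–C4 of ring A) in a 6-(enolendo)-exo-trig aldol addition. The centres at C1, C2 and C3 are carried over unchanged, since the aldehyde α-carbon is quaternary and cannot enolise and the medium is close to neutral. The one new centre, the C4 carbinol, is set by the substrate in the chair-like aldol transition state, where the aldehyde oxygen turns away from the 1,3-related C2 oxygen (former sugar O3), so the hydroxyl should end up α, trans to the C2 and C3 oxygens, the usual preference of this reaction relative to the sugar C3 substituent. The step needs attack of mercury on the enol ether and not on the anisyl ring, and no β-elimination of the new hydroxyl; the much higher nucleophilicity of the enol ether, the catalytic loading and the mild aqueous medium should secure both.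

Step 9
Reactants: 12 ring-A ketone [1β-OTBS; 2β-OPMB; 3β-OH; 3α-CH3; 4α-OH]
Product: 13 4-O-triethylsilyl ether of 12 [ring A: C6 ketone; 1β-OTBS; 2β-OPMB; 3β-OH; 3α-CH3; 4α-OTES]
Conditions: TESCl, imidazole, DMF, 0 °C
Reagents that add atoms: chlorotriethylsilane, CC[Si](Cl)(CC)CC
Why: Silylation is selective for the secondary carbinol over the tertiary one and blocks retro-aldol and β-elimination pathways of the β-hydroxy ketone in the next step.

Step 10
Reactants: 13 silylated ring-A ketone; 14 trimethyl phosphonoacetate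
Product: 15 methyl 2-(ring-A-6-ylidene)acetate, E/Z mixture [1β-OTBS; 2β-OPMB; 3β-OH; 3α-CH3; 4α-OTES]
Conditions: 14 (1.6 equiv), NaH (1.5 equiv), THF, 0 °C (anion preformed); then 13, 0 °C to rt
Reagents that add atoms: trimethyl phosphonoacetate (14), COC(=O)CP(=O)(OC)OC
Why: Horner–Wadsworth–Emmons olefination with the preformed, weakly basic phosphonate anion installs C7 and C8 on the ketone; the alkene geometry does not matter because the alkene is reduced later.

Step 11
Reactants: 15 methyl 2-(ring-A-6-ylidene)acetate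
Product: 16 methyl 2-(ring-A-6-ylidene)acetate with free C4 hydroxyl [1β-OTBS; 2β-OPMB; 3β-OH; 3α-CH3; 4α-OH]
Conditions: pyridinium p-toluenesulfonate (cat.), MeOH/CH2Cl2, 0 °C to rt
Reagents that add atoms: none
Why: Mild acid-catalysed methanolysis removes the secondary triethylsilyl ether in the presence of the more hindered TBS ether and the PMB ether and frees the C4 hydroxyl as a directing group.

Step 12
Reactants: 16 hydroxy enoate
Product: 17 methyl 2-(ring-A-6β-yl)acetate [6α-H; 1β-OTBS; 2β-OPMB; 3β-OH; 3α-CH3; 4α-OH]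
Conditions: [Ir(cod)(PCy3)(py)]PF6 (10 mol %), H2 (1 atm), CH2Cl2, rt
Reagents that add atoms: none
Why: Hydroxyl-directed homogeneous hydrogenation should deliver hydrogen to the alkene face syn to the homoallylic C4 hydroxyl (α face), which sets C6 with the acetate arm β, cis to the C1 oxygen.

Step 13
Reactants: 17 methyl 2-(ring-A-6β-yl)acetate
Product: 18 4α-methanesulfonate of 17 [1β-OTBS; 2β-OPMB; 3β-OH; 3α-CH3; 4α-OMs]
Conditions: MsCl, Et3N, CH2Cl2, 0 °C
Reagents that add atoms: methanesulfonyl chloride, CS(=O)(=O)Cl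
Why: Sulfonylation is selective for the secondary C4 hydroxyl over the tertiary C3 hydroxyl and turns it into a leaving group.

Step 14
Reactants: 18 mesylate
Product: 19 methyl 2-(ring-A-6β-yl)acetate with 3β,4β-oxirane [1β-OTBS; 2β-OPMB; 3α-CH3]
Conditions: K2CO3, MeOH, rt
Reagents that add atoms: none
Why: Intramolecular Williamson (3-exo-tet) displacement of the α-mesylate by the trans C3 alkoxide proceeds with inversion at C4 and should give the β-oxirane, cis to the C2 oxygen as in the target.

Step 15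
Reactants: 19 epoxy ester
Product: 20 2-(ring-A-6β-yl)acetaldehyde [1β-OTBS; 2β-OPMB; 3β,4β-epoxy; 3α-CH3]
Conditions: DIBAL-H (1.1 equiv), CH2Cl2, −78 °C; Rochelle salt work-up
Reagents that add atoms: none
Why: Partial reduction of the methyl ester with DIBAL-H at low temperature stops at the aluminium hemiacetal and gives the aldehyde on work-up, the oxirane and the ethers being inert at this temperature.

Step 16
Reactants: 20 aldehyde; 21 N,N-dimethylmethyleneiminium iodide (Eschenmoser salt)
Product: 23 2-(ring-A-6β-yl)prop-2-enal [1β-OTBS; 2β-OPMB; 3β,4β-epoxy; 3α-CH3], via Mannich base 22 (not isolated)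
Conditions: 21, Et3N, CH2Cl2, rt
Reagents that add atoms: N,N-dimethylmethyleneiminium iodide (21), C=[N+](C)C.[I-]
Why: Mannich reaction of the aldehyde enol with the iminium salt followed by β-elimination of dimethylamine from 22 is the standard α-methylenation of aldehydes and creates the C7 exo-methylene.

Step 17
Reactants: 23 2-substituted acrolein; 24 (−)-B-allyldiisopinocampheylborane (from (+)-α-pinene)
Product: 25 (3S)-2-(ring-A-6β-yl)hexa-1,5-dien-3-ol, i.e. the (8S) homoallylic alcohol [1β-OTBS; 2β-OPMB; 3β,4β-epoxy; 3α-CH3]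
Conditions: 24 (1 M in pentane), Et2O, −78 °C; then NaOH, H2O2, 0 °C to rt
Reagents that add atoms: (−)-B-allyldiisopinocampheylborane (24), C=CCB([C@@H]1C[C@@H]2C[C@H]([C@H]1C)C2(C)C)[C@@H]1C[C@@H]2C[C@H]([C@H]1C)C2(C)C
Why: Brown asymmetric allylboration through a closed chair transition state is reagent-controlled; the reagent from (+)-α-pinene adds allyl to the Si face of the enal and should give the (8S) carbinol.

Step 18
Reactants: 25 (8S) homoallylic alcohol; 26 angelic acid, (Z)-2-methylbut-2-enoic acid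
Product: 27 (8S) angelate of 25 [1β-OTBS; 2β-OPMB; 3β,4β-epoxy; 3α-CH3]
Conditions: 26, 2,4,6-trichlorobenzoyl chloride, Et3N, toluene, rt, salt filtered off; then 25, toluene, 75 °C
Reagents that add atoms: angelic acid (26), C/C=C(/C)C(=O)O
Why: Acylation by the mixed 2,4,6-trichlorobenzoic anhydride of angelic acid (Yamaguchi-type esterification without DMAP) avoids the nucleophile-induced Z to E isomerisation of the angeloyl group.

Step 19
Reactants: 27 (8S) angelate; 28 2-methyl-2-butene
Product: 29 (3S)-6-methyl-2-(ring-A-6β-yl)hepta-1,5-dien-3-yl (Z)-2-methylbut-2-enoate [1β-OTBS; 2β-OPMB; 3β,4β-epoxy; 3α-CH3]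
Conditions: 28 (excess), second-generation Grubbs catalyst RuCl2(H2IMes)(PCy3)(=CHPh) (5 mol %), CH2Cl2, 40 °C
Reagents that add atoms: 2-methyl-2-butene (28), CC=C(C)C
Why: Olefin cross-metathesis with excess 2-methyl-2-butene turns the monosubstituted alkene into the prenyl group, while the hindered 1,1-disubstituted alkene and the electron-poor angelate alkene should not react.

Step 20
Reactants: 29 prenyl angelate
Product: 30 C1 alcohol [1β-OH; 2β-OPMB; 3β,4β-epoxy; 3α-CH3; chain as in 29]
Conditions: TBAF, AcOH (1:1), THF, rt to 40 °C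
Reagents that add atoms: none
Why: Fluoride-induced desilylation buffered with acetic acid frees the C1 hydroxyl without base-mediated acyl transfer or opening of the oxirane.

Step 21
Reactants: 30 C1 alcohol; 31 (R)-2-methylbutanoic acid
Product: 32 C1 (R)-2-methylbutanoate [1β-O-acyl; 2β-OPMB; 3β,4β-epoxy; 3α-CH3; chain as in 29]
Conditions: 31, N,N'-dicyclohexylcarbodiimide, DMAP (cat.), CH2Cl2, 0 °C to rt
Reagents that add atoms: (R)-2-methylbutanoic acid (31), CC[C@@H](C)C(=O)O
Why: Steglich esterification acylates the only free hydroxyl with the enantiopure acid under conditions that should not epimerise its α centre.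

Step 22
Reactants: 32 diester
Product: 33 2-O-(4-methoxybenzyl) ether of the target, with the (10R) side-chain oxirane
Conditions: D-fructose-derived Shi ketone (0.3 equiv), Oxone, K2CO3, Bu4NHSO4, MeCN/dimethoxymethane/aq. Na2B4O7–EDTA buffer, 0 °C
Reagents that add atoms: potassium peroxymonosulfate (active part of Oxone), [K+].[O-]S(=O)(=O)OO
Why: Shi asymmetric epoxidation by the chiral dioxirane is selective for the electron-rich trisubstituted prenyl alkene over the deactivated 1,1-disubstituted and conjugated alkenes and, through the spiro transition state, should give the (10R) oxirane.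

Step 23
Reactants: 33 PMB ether of the target
Product: 34 target CNP0181486.1: ring A with 1β-[(R)-2-methylbutanoyloxy], 2β-OH, 3β,4β-epoxy-3α-methyl and 6β-[(3S)-3-(angeloyloxy)-4-((2R)-3,3-dimethyloxiran-2-yl)but-1-en-2-yl]
Conditions: DDQ, CH2Cl2/pH 7 phosphate buffer 10:1, 0 °C to rt
Reagents that add atoms: none
Why: Oxidative cleavage of the PMB ether by DDQ (hydride abstraction, then hydrolysis of the oxocarbenium ion) under buffered neutral conditions releases the C2 hydroxyl last, so neither acyl migration from C1 nor opening of the two oxiranes should occur.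

**Compound list**

1 | methyl 2,3-anhydro-4,6-O-benzylidene-α-D-mannopyranoside | CO[C@@H]1[C@H]2O[C@H]2[C@@H]3O[C@H](c4ccccc4)OC[C@H]3O1 | starting material
2 | 4-methoxybenzyl alcohol | COc1ccc(CO)cc1 | starting material
3 | methyl 4,6-O-benzylidene-3-O-(4-methoxybenzyl)-α-D-altropyranoside | CO[C@@H]1[C@@H](O)[C@H](OCc2ccc(OC)cc2)[C@@H]3O[C@H](c4ccccc4)OC[C@H]3O1 | intermediate
4 | methyl 4,6-O-benzylidene-3-O-(4-methoxybenzyl)-α-D-ribo-hexopyranosid-2-ulose | CO[C@@H]1C(=O)[C@H](OCc2ccc(OC)cc2)[C@@H]3O[C@H](c4ccccc4)OC[C@H]3O1 | intermediate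
5 | methylmagnesium bromide | C[Mg]Br | starting material
6 | methyl 4,6-O-benzylidene-3-O-(4-methoxybenzyl)-2-C-methyl-α-D-allopyranoside | CO[C@@H]1[C@](C)(O)[C@H](OCc2ccc(OC)cc2)[C@@H]3O[C@H](c4ccccc4)OC[C@H]3O1 | intermediate
7 | methyl 3-O-(4-methoxybenzyl)-2-C-methyl-α-D-allopyranoside | CO[C@@H]1[C@](C)(O)[C@H](OCc2ccc(OC)cc2)[C@H](O)[C@@H](CO)O1 | intermediate
8 | methyl 6-deoxy-6-iodo-3-O-(4-methoxybenzyl)-2-C-methyl-α-D-allopyranoside | CO[C@@H]1[C@](C)(O)[C@H](OCc2ccc(OC)cc2)[C@H](O)[C@@H](CI)O1 | intermediate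
9 | methyl 4-O-(tert-butyldimethylsilyl)-6-deoxy-6-iodo-3-O-(4-methoxybenzyl)-2-C-methyl-α-D-allopyranoside | CO[C@@H]1[C@](C)(O)[C@H](OCc2ccc(OC)cc2)[C@H](O[Si](C)(C)C(C)(C)C)[C@@H](CI)O1 | intermediate
10 | methyl 4-O-(tert-butyldimethylsilyl)-6-deoxy-3-O-(4-methoxybenzyl)-2-C-methyl-α-D-ribo-hex-5-enopyranoside (key-step precursor) | CO[C@@H]1[C@](C)(O)[C@H](OCc2ccc(OC)cc2)[C@H](O[Si](C)(C)C(C)(C)C)C(=C)O1 | intermediate
11 | 4-O-(tert-butyldimethylsilyl)-6-deoxy-3-O-(4-methoxybenzyl)-2-C-methyl-6-(trifluoroacetoxymercurio)-D-ribo-hexos-5-ulose, open-chain form | O=C[C@](C)(O)[C@H](OCc1ccc(OC)cc1)[C@H](O[Si](C)(C)C(C)(C)C)C(=O)C[Hg]OC(=O)C(F)(F)F | intermediate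
12 | (2S,3R,4S,5R)-2-(tert-butyldimethylsilyloxy)-4,5-dihydroxy-3-(4-methoxybenzyloxy)-4-methylcyclohexanone (key-step product; ring A: C6 ketone, 1β-OTBS, 2β-OPMB, 3β-OH, 3α-CH3, 4α-OH) | O=C1C[C@@H](O)[C@](C)(O)[C@H](OCc2ccc(OC)cc2)[C@@H]1O[Si](C)(C)C(C)(C)C | intermediate
13 | 4α-O-triethylsilyl ether of 12 | O=C1C[C@@H](O[Si](CC)(CC)CC)[C@](C)(O)[C@H](OCc2ccc(OC)cc2)[C@@H]1O[Si](C)(C)C(C)(C)C | intermediate
14 | trimethyl phosphonoacetate | COC(=O)CP(=O)(OC)OC | starting material
15 | methyl 2-(ring-A-6-ylidene)acetate, E/Z mixture (1β-OTBS, 2β-OPMB, 3β-OH, 3α-CH3, 4α-OTES) | COC(=O)C=C1C[C@@H](O[Si](CC)(CC)CC)[C@](C)(O)[C@H](OCc2ccc(OC)cc2)[C@@H]1O[Si](C)(C)C(C)(C)C | intermediate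
16 | methyl 2-(ring-A-6-ylidene)acetate, E/Z mixture, 4α-OH free | COC(=O)C=C1C[C@@H](O)[C@](C)(O)[C@H](OCc2ccc(OC)cc2)[C@@H]1O[Si](C)(C)C(C)(C)C | intermediate
17 | methyl 2-(ring-A-6β-yl)acetate (1β-OTBS, 2β-OPMB, 3β-OH, 3α-CH3, 4α-OH) | COC(=O)C[C@@H]1C[C@@H](O)[C@](C)(O)[C@H](OCc2ccc(OC)cc2)[C@@H]1O[Si](C)(C)C(C)(C)C | intermediate
18 | 4α-methanesulfonate of 17 | COC(=O)C[C@@H]1C[C@@H](OS(C)(=O)=O)[C@](C)(O)[C@H](OCc2ccc(OC)cc2)[C@@H]1O[Si](C)(C)C(C)(C)C | intermediate
19 | methyl 2-(ring-A-6β-yl)acetate with 3β,4β-oxirane (1β-OTBS, 2β-OPMB, 3α-CH3) | COC(=O)C[C@@H]1C[C@@H]2O[C@]2(C)[C@H](OCc3ccc(OC)cc3)[C@@H]1O[Si](C)(C)C(C)(C)C | intermediate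
20 | 2-(ring-A-6β-yl)acetaldehyde (substituents as in 19) | O=CC[C@@H]1C[C@@H]2O[C@]2(C)[C@H](OCc3ccc(OC)cc3)[C@@H]1O[Si](C)(C)C(C)(C)C | intermediate
21 | N,N-dimethylmethyleneiminium iodide | C=[N+](C)C.[I-] | starting material
22 | 3-(dimethylamino)-2-(ring-A-6β-yl)propanal, mixture at C7 | CN(C)CC(C=O)[C@@H]1C[C@@H]2O[C@]2(C)[C@H](OCc3ccc(OC)cc3)[C@@H]1O[Si](C)(C)C(C)(C)C | intermediate
23 | 2-(ring-A-6β-yl)prop-2-enal | C=C(C=O)[C@@H]1C[C@@H]2O[C@]2(C)[C@H](OCc3ccc(OC)cc3)[C@@H]1O[Si](C)(C)C(C)(C)C | intermediate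
24 | (−)-B-allyldiisopinocampheylborane, from (+)-α-pinene | C=CCB([C@@H]1C[C@@H]2C[C@H]([C@H]1C)C2(C)C)[C@@H]1C[C@@H]2C[C@H]([C@H]1C)C2(C)C | starting material
25 | (3S)-2-(ring-A-6β-yl)hexa-1,5-dien-3-ol, (8S) | C=C([C@H](CC=C)O)[C@@H]1C[C@@H]2O[C@]2(C)[C@H](OCc3ccc(OC)cc3)[C@@H]1O[Si](C)(C)C(C)(C)C | intermediate
26 | angelic acid, (Z)-2-methylbut-2-enoic acid | C/C=C(/C)C(=O)O | starting material
27 | (8S) angelate of 25 | C=C([C@H](CC=C)OC(=O)/C(C)=C\C)[C@@H]1C[C@@H]2O[C@]2(C)[C@H](OCc3ccc(OC)cc3)[C@@H]1O[Si](C)(C)C(C)(C)C | intermediate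
28 | 2-methyl-2-butene | CC=C(C)C | starting material
29 | (3S)-6-methyl-2-(ring-A-6β-yl)hepta-1,5-dien-3-yl (Z)-2-methylbut-2-enoate (1β-OTBS, 2β-OPMB) | C=C([C@H](CC=C(C)C)OC(=O)/C(C)=C\C)[C@@H]1C[C@@H]2O[C@]2(C)[C@H](OCc3ccc(OC)cc3)[C@@H]1O[Si](C)(C)C(C)(C)C | intermediate
30 | C1 alcohol from 29 (1β-OH, 2β-OPMB) | C=C([C@H](CC=C(C)C)OC(=O)/C(C)=C\C)[C@@H]1C[C@@H]2O[C@]2(C)[C@H](OCc3ccc(OC)cc3)[C@@H]1O | intermediate
31 | (R)-2-methylbutanoic acid | CC[C@@H](C)C(=O)O | starting material
32 | C1 (R)-2-methylbutanoate of 30 | C=C([C@H](CC=C(C)C)OC(=O)/C(C)=C\C)[C@@H]1C[C@@H]2O[C@]2(C)[C@H](OCc3ccc(OC)cc3)[C@@H]1OC(=O)[C@H](C)CC | intermediate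
33 | 2-O-(4-methoxybenzyl) ether of the target, (10R) oxirane | C=C([C@H](C[C@H]1OC1(C)C)OC(=O)/C(C)=C\C)[C@@H]1C[C@@H]2O[C@]2(C)[C@H](OCc3ccc(OC)cc3)[C@@H]1OC(=O)[C@H](C)CC | intermediate
34 | CNP0181486.1 | C=C([C@H](C[C@H]1OC1(C)C)OC(=O)/C(C)=C\C)[C@@H]1C[C@@H]2O[C@]2(C)[C@H](O)[C@@H]1OC(=O)[C@H](C)CC | target

**Step count and risks**

Total step count: 23. Longest linear sequence: 23 steps (1 to 34).

Steps most likely to fail:

- Step 8 (key step). What may go wrong: poor facial selectivity in the aldol closure, so that the new carbinol forms cis to the C2 oxygen, or loss of the catalyst through mercuration of the anisyl ring. Fallback: the route sets out again from 10 without metal. Mild acid hydrolysis of the enol ether (pyridinium p-toluenesulfonate, THF/H2O, rt) should give the free 1,5-dicarbonyl compound 4-O-(tert-butyldimethylsilyl)-6-deoxy-3-O-(4-methoxybenzyl)-2-C-methyl-D-ribo-hexos-5-ulose F1. A reversible amine-catalysed intramolecular aldol addition (pyrrolidinium acetate, DMSO, rt) then closes the same C4–C5 bond under equilibrating conditions. These should place the new hydroxyl equatorial in the chair that keeps the C1 and C3 oxygens equatorial, which is the required α orientation. The route is rejoined at 12.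

- Step 12. What may go wrong: delivery of hydrogen to the β face (direction by the tertiary C3 hydroxyl or by the ester) or stalling of the reduction of the hindered conjugated alkene. Fallback: the alkene is moved into the ring so that the C4 hydroxyl becomes allylic. From 13, kinetic deprotonation at C5 (KHMDS, 2.2 equiv, THF, −78 °C) and trapping with PhNTf2 should give the C5=C6 enol triflate of the ring-A ketone F2. Negishi coupling with the Reformatsky reagent BrZnCH2CO2Me (Pd(PPh3)4, THF, 50 °C) gives methyl 2-(ring-A-cyclohex-5-en-6-yl)acetate with 4α-OTES F3. Methanolysis (pyridinium p-toluenesulfonate, MeOH) gives the allylic alcohol, methyl 2-(ring-A-cyclohex-5-en-6-yl)acetate with 4α-OH F4. Hydrogenation with [Ir(cod)(PCy3)(py)]PF6 is then directed across the ring alkene from the α face and rejoins the route at 17.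

- Step 18. What may go wrong: Z to E isomerisation of the acyl group during the acylation, or no acylation of the hindered allylic carbinol. Fallback: the Z alkene is built on the molecule. From 25, esterification with 2-[bis(2,2,2-trifluoroethoxy)phosphoryl]propanoic acid (N,N'-dicyclohexylcarbodiimide, DMAP, CH2Cl2) gives the C8 2-[bis(2,2,2-trifluoroethoxy)phosphoryl]propanoate of 25 F5. A Still–Gennari olefination with acetaldehyde (KHMDS, 18-crown-6, THF, −78 °C) should then give the (Z)-2-methylbut-2-enoate and rejoin the route at 27.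

**Further compounds**

F1 | step 8 | 4-O-(tert-butyldimethylsilyl)-6-deoxy-3-O-(4-methoxybenzyl)-2-C-methyl-D-ribo-hexos-5-ulose, open-chain form | O=C[C@](C)(O)[C@H](OCc1ccc(OC)cc1)[C@H](O[Si](C)(C)C(C)(C)C)C(C)=O
F2 | step 12 | C5=C6 enol triflate of the ring-A ketone (1β-OTBS, 2β-OPMB, 3β-OH, 3α-CH3, 4α-OTES) | FC(F)(F)S(=O)(=O)OC1=C[C@@H](O[Si](CC)(CC)CC)[C@](C)(O)[C@H](OCc2ccc(OC)cc2)[C@@H]1O[Si](C)(C)C(C)(C)C
F3 | step 12 | methyl 2-(ring-A-cyclohex-5-en-6-yl)acetate with 4α-OTES | COC(=O)CC1=C[C@@H](O[Si](CC)(CC)CC)[C@](C)(O)[C@H](OCc2ccc(OC)cc2)[C@@H]1O[Si](C)(C)C(C)(C)C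
F4 | step 12 | methyl 2-(ring-A-cyclohex-5-en-6-yl)acetate with 4α-OH | COC(=O)CC1=C[C@@H](O)[C@](C)(O)[C@H](OCc2ccc(OC)cc2)[C@@H]1O[Si](C)(C)C(C)(C)C
F5 | step 18 | C8 2-[bis(2,2,2-trifluoroethoxy)phosphoryl]propanoate of 25 | C=C([C@H](CC=C)OC(=O)C(C)P(=O)(OCC(F)(F)F)OCC(F)(F)F)[C@@H]1C[C@@H]2O[C@]2(C)[C@H](OCc3ccc(OC)cc3)[C@@H]1O[Si](C)(C)C(C)(C)C
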